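What is left at 8.0 min cannot be solid, since both runs read 0% of it there, so the unreacted part of the flask is whatever has only dissolved.

| flask | solid substrate | acid | scavenger | remark | time |
|---|---|---|---|---|---|
| east | 2 mM | 0.10 mM | 1 mM | run made earlier |  |
| south | 2 mM | 0.15 mM | 1 mM | run made earlier |  |
| flask | 2.0 mM | 0.200 mM | 1.00 mM |  | 8.0 min |

| run | time / min | solid substrate / % | target / % |
|---|---|---|---|
| east | 2.00 | 73.5 | 6.3 |
| east | 4.00 | 49.3 | 6.6 |
| east | 6.00 | 25.2 | 7.3 |
| east | 8.00 | 0 | 7.5 |
| south | 1.00 | 86.3 | 3.4 |
| south | 3.00 | 60.2 | 8.0 |
| south | 5.00 | 35.0 | 7.3 |
| south | 8.00 | 0 | 5.9 |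

(standard deviation of a reading: 0.5 percentage points)

- part of the solid substrate that has reacted (what has only dissolved counts as not reacted) at 8.0 min
- pH of the solution at 8.0 min

- acid is the free proton; pH is minus the decimal logarithm of its molar concentration
- solid, in amounts per volume of the solution: solid substrate
- at the start none of the solid substrate is in solution
- what has only dissolved of solid substrate counts as not reacted
- apart from what has only dissolved, what has gone from solid substrate into another species counts as reacted, even if it can come back

We reckon that leftover by subtraction. In the south run the solid goes at 0.128 min⁻¹ of the charge, and in the east run at 0.121 min⁻¹. Target in the south run flattens near 7.65%, and a flat level means a quasi-steady state, with target lost as fast as it is fed. That gives a loss constant of 1.68 min⁻¹. Applied to the south readings, it means 22.0% of the charge has passed beyond target by 3.00 min. Taking this and the standing target from the solid gone leaves 9.84%: the standing pool, dissolved but not yet reacted.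

The pool drains at feed over pool, 1.30 min⁻¹. The south run and the flask differ in acid, 0.15 mM against 0.200 mM. In the south run the solid ends near 7.80 min, so its pool has shrunk to 7.55% at the last reading. We carry that pool over to the flask and commit to about 92.5% reacted there. Target in the east run exceeds that run's acid charge, so we treat acid as a catalyst and keep the pH of the charge, 3.70.

The forecast gives 65% and pH 3.75, on the ground that “Scavenger capacity (50% plus target) may cap this”.

The flask gives 94.7% and pH 3.68.

    weak acid ⇌ conjugate base + acid, settled at all times (K = 2.00 × 10⁻⁶ M)
    target → over-reaction product (k = 0.0271 s⁻¹)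
    solid substrate ⇌ starting material, rate k3*(cs3 - [starting material]) while solid is left; crystals form when [starting material] > cs3 (solubility = 1.10 mM, k = 0.00468 s⁻¹)
    starting material + weak acid ⇌ idle adduct, settled at all times (K = 1200 M⁻¹)
    starting material + acid → weak acid + acid + target (k = 65.4 M⁻¹ s⁻¹)
    weak acid + scavenger → scavenged by-product (k = 586 M⁻¹ s⁻¹)
    starting material → weak acid + target (k = 0.0104 s⁻¹)

In the flask the pool is the starting material, 9.00% at 4.00 min, below the south run's 9.84%, and 5.35% at 8.00 min. The neighbouring flask changes the scavenger alone, to 4.0 mM. Neither feed nor drain in our reckoning contains scavenger, so it carries the flask's pool over unchanged. Its starting material ends at 5.58%, with 53% of its scavenger still there, against 0% in the flask, and 94.4% has reacted.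

The earlier runs and the new flask stem from a simulated flask on assumed constants; noise was put on by code.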